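**Retrosynthetic overview**
1. Feature: the oxygen on C3 (ring C) and the benzylic CH2 of the C2' prenyl chain (ring B) face each other across the C2–C1' bond. Joining them defines a six-membered ring made of C2, C3, O, CH2, C2' and C1', which serves as a temporary tether.
2. Endgame disconnections: the prenyl chain comes from ArCH2Br and an isobutenylstannane (Stille). ArCH2Br plus 3-OAc come from the cyclic benzylic ether (acylative opening). The C2–C1' bond comes from intramolecular direct arylation of a 3-(2-bromobenzyloxy)chromone at C2–H.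
3. The precursor is split at its O–CH2 bond (Mitsunobu) into a ring A/C 3-hydroxychromone and a ring B/D bromochromanylmethanol.
4. Ring A/C starts from phloroacetophenone: 4-O-prenylation, Claisen rearrangement of the symmetrical, para-blocked ether (sets the C8 1,1-dimethylallyl group), enaminone, acyloxylative annulation. Ring B/D starts from protocatechualdehyde: propargyl Claisen chromene synthesis, hydrogenation, reduction, bromination para to the chroman oxygen.
5. Ring order: ring C (step 5) and chroman ring D (step 9) are made in separate branches, the temporary ether ring E closes in step 14 and is reopened in step 17.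

Key step: step 14

Assumption: the target has no stereocentre and no stereodefined double bond, so no stereocontrol is needed. In ring B the two oxygens lie meta and para to the benzylic carbon, so a 3,4-dioxygenated benzaldehyde is taken as the ring B source.

**Step 1**
Reactants: 1 2,4,6-trihydroxyacetophenone; 2 prenyl bromide
Product: 3 1-[2,6-dihydroxy-4-(3-methylbut-2-enyloxy)phenyl]ethanone
Conditions: K2CO3 (1.1 equiv), acetone, reflux
Reagents that add atoms: none
Why: Williamson ether synthesis, in which both ortho hydroxyls are held in hydrogen bonds to the acetyl group, so the more acidic free 4-OH is the one ionised and alkylated on oxygen.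

**Step 2**
Reactants: 3 1-[2,6-dihydroxy-4-(3-methylbut-2-enyloxy)phenyl]ethanone
Product: 5 1-[2,4,6-trihydroxy-3-(2-methylbut-3-en-2-yl)phenyl]ethanone, via ortho-dienone 4 (not isolated)
Conditions: PhNEt2, 200 °C, sealed tube, Ar
Reagents that add atoms: none
Why: Aromatic Claisen rearrangement, in which the two ortho positions of the symmetrical ether are equivalent and the para position carries the acetyl group, so the [3,3] shift with allyl inversion and enolisation of dienone 4 can only place the 1,1-dimethylallyl group at C3.

**Step 3**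
Reactants: 5 1-[2,4,6-trihydroxy-3-(2-methylbut-3-en-2-yl)phenyl]ethanone
Product: 6 1-[2-hydroxy-4,6-bis(methoxymethoxy)-3-(2-methylbut-3-en-2-yl)phenyl]ethanone
Conditions: MOMCl (2.2 equiv), i-Pr2NEt, CH2Cl2, 0 °C to rt
Reagents that add atoms: chloromethyl methyl ether COCCl
Why: Selective MOM ether formation, in which the 2-OH is chelated to the ketone and wedged between the acetyl group and the quaternary carbon, so the 4-OH and the unhindered 6-OH react and the oxygen that becomes O1 stays free.

**Step 4**
Reactants: 6 1-[2-hydroxy-4,6-bis(methoxymethoxy)-3-(2-methylbut-3-en-2-yl)phenyl]ethanone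
Product: 7 (E)-3-(dimethylamino)-1-[2-hydroxy-4,6-bis(methoxymethoxy)-3-(2-methylbut-3-en-2-yl)phenyl]prop-2-en-1-one
Conditions: Me2NCH(OMe)2, toluene, 95 °C
Reagents that add atoms: N,N-dimethylformamide dimethyl acetal COC(OC)N(C)C
Why: Enaminone condensation of a methyl ketone with an amide acetal, the standard entry to chromones from 2-hydroxyacetophenones, which leaves MOM ethers and the vinyl group untouched.

**Step 5**
Reactants: 7 (E)-3-(dimethylamino)-1-[2-hydroxy-4,6-bis(methoxymethoxy)-3-(2-methylbut-3-en-2-yl)phenyl]prop-2-en-1-one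
Product: 9 5,7-bis(methoxymethoxy)-8-(2-methylbut-3-en-2-yl)-4-oxo-4H-chromen-3-yl benzoate, via alpha-benzoyloxy enaminone 8 (not isolated)
Conditions: (BzO)2 (1.3 equiv), MeCN, 70 °C
Reagents that add atoms: dibenzoyl peroxide O=C(OOC(=O)c1ccccc1)c1ccccc1
Why: C–H acyloxylation and chromone annulation of an ortho-hydroxyaryl enaminone with a diacyl peroxide, in which the nucleophilic alpha carbon attacks the O–O bond to give 8 and the phenol then adds to the beta carbon and expels dimethylamine, closing ring C with the C3 oxygen in place.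

**Step 6**
Reactants: 9 5,7-bis(methoxymethoxy)-8-(2-methylbut-3-en-2-yl)-4-oxo-4H-chromen-3-yl benzoate
Product: 10 3-hydroxy-5,7-bis(methoxymethoxy)-8-(2-methylbut-3-en-2-yl)-4H-chromen-4-one
Conditions: K2CO3 (1.5 equiv), MeOH, 0 °C
Reagents that add atoms: none
Why: Methanolysis (transesterification) of an activated enol ester, which is much faster than methoxide addition at C2, and the 3-olate that forms shields the pyranone from further attack.

**Step 7**
Reactants: 11 3,4-dihydroxybenzaldehyde
Product: 12 3-hydroxy-4-(methoxymethoxy)benzaldehyde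
Conditions: MOMCl (1.05 equiv), K2CO3 (1.1 equiv), acetone, 0 °C to rt
Reagents that add atoms: chloromethyl methyl ether COCCl
Why: Regioselective O-alkylation, in which the 4-OH para to the formyl group is the more acidic one, so one equivalent of base and MOMCl protects it and leaves the 3-OH free.

**Step 8**
Reactants: 12 3-hydroxy-4-(methoxymethoxy)benzaldehyde; 13 3-chloro-3-methylbut-1-yne
Product: 14 4-(methoxymethoxy)-3-[(2-methylbut-3-yn-2-yl)oxy]benzaldehyde
Conditions: K2CO3, KI (cat.), CuI (cat.), DMF, 65 °C
Reagents that add atoms: none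
Why: Copper-assisted Williamson-type propargylation of a phenol with a tertiary propargylic chloride, the usual way to aryl 1,1-dimethylpropargyl ethers.

**Step 9**
Reactants: 14 4-(methoxymethoxy)-3-[(2-methylbut-3-yn-2-yl)oxy]benzaldehyde
Product: 16 8-(methoxymethoxy)-2,2-dimethyl-2H-chromene-5-carbaldehyde, via ortho-allenylphenol 15 (not isolated)
Conditions: PhNEt2, 190 °C, Ar
Reagents that add atoms: none
Why: Aromatic propargyl Claisen rearrangement, in which only C2 is a free ortho position, so the [3,3] shift gives allenylphenol 15, which passes by 1,5-hydrogen shift and 6π electrocyclisation to the 2,2-dimethylchromene (ring D).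

**Step 10**
Reactants: 16 8-(methoxymethoxy)-2,2-dimethyl-2H-chromene-5-carbaldehyde
Product: 17 8-(methoxymethoxy)-2,2-dimethylchromane-5-carbaldehyde
Conditions: H2 (1 atm), Pd/C (10 wt%), EtOAc, rt
Reagents that add atoms: none
Why: Catalytic hydrogenation, in which the cis-disubstituted styrene-type double bond is saturated far faster than the aryl aldehyde is reduced in a neutral aprotic solvent.

**Step 11**
Reactants: 17 8-(methoxymethoxy)-2,2-dimethylchromane-5-carbaldehyde
Product: 18 [8-(methoxymethoxy)-2,2-dimethylchroman-5-yl]methanol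
Conditions: NaBH4, MeOH, 0 °C
Reagents that add atoms: none
Why: Borohydride reduction of the aldehyde, with no other reducible group present.

**Step 12**
Reactants: 18 [8-(methoxymethoxy)-2,2-dimethylchroman-5-yl]methanol
Product: 19 [6-bromo-8-(methoxymethoxy)-2,2-dimethylchroman-5-yl]methanol
Conditions: NBS (1.05 equiv), MeCN, 0 °C, dark
Reagents that add atoms: N-bromosuccinimide O=C1CCC(=O)N1Br
Why: Electrophilic aromatic bromination, in which the ring-locked chroman oxygen is the strongest donor and directs para to C6, as in the 6-bromination of veratryl alcohol, while C7 is only ortho to the weaker MOM-ether donor.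

**Step 13**
Reactants: 10 3-hydroxy-5,7-bis(methoxymethoxy)-8-(2-methylbut-3-en-2-yl)-4H-chromen-4-one; 19 [6-bromo-8-(methoxymethoxy)-2,2-dimethylchroman-5-yl]methanol
Product: 20 3-{[6-bromo-8-(methoxymethoxy)-2,2-dimethylchroman-5-yl]methoxy}-5,7-bis(methoxymethoxy)-8-(2-methylbut-3-en-2-yl)-4H-chromen-4-one
Conditions: PPh3, DIAD, THF, 0 °C to rt
Reagents that add atoms: none
Why: Mitsunobu etherification, in which the acidic 3-hydroxychromone is alkylated on oxygen by the activated primary benzylic alcohol under neutral conditions that spare the bromide, the MOM ethers and the base-sensitive C2–H pyranone.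

**Step 14**
Reactants: 20 3-{[6-bromo-8-(methoxymethoxy)-2,2-dimethylchroman-5-yl]methoxy}-5,7-bis(methoxymethoxy)-8-(2-methylbut-3-en-2-yl)-4H-chromen-4-one
Product: 21 tris-MOM ether-bridged pentacycle (flavonol skeleton with O3 and C2' linked by CH2; 5,7,5'-tris(methoxymethoxy), 8-(2-methylbut-3-en-2-yl), 3',4'-fused 2,2-dimethylchroman)
Conditions: Pd(OAc)2 (5 mol%), PCy3·HBF4 (10 mol%), PivOH (30 mol%), K2CO3 (2 equiv), DMA, 110 °C, Ar
Reagents that add atoms: none
Why: Zerovalent palladium formed from Pd(OAc)2 and PCy3 inserts into the C1'–Br bond, pivalate replaces bromide on divalent palladium, and the carboxylate removes the acidic C2–H proton while the metal binds C2 (concerted metalation–deprotonation), giving a seven-membered palladacycle that collapses by reductive elimination to the C2–C1' bond. The closest known reaction type is the intramolecular direct arylation of 2-bromobenzyl aryl ethers to benzo[c]chromenes and of 2-bromobenzyl ethers of hydroxypyranones and hydroxycoumarins, together with the palladium-catalysed C2–H arylation of chromones. The one ring closed is the six-membered ether ring C2–C3–O–CH2–C2'–C1', formed by reductive elimination from the seven-membered metallacycle and counting as a 6-endo closure on the C2=C3 bond, and a Heck-type carbopalladation followed by base-assisted loss of HPdBr through the oxygen-bound enolate would give the same product. No stereocentre is formed. Site selectivity is needed and is secured by the three-atom tether, which lets the arylpalladium reach only C2–H and turns a hindered ortho-substituted biaryl-type union into an intramolecular one. Chemoselectivity over a Heck reaction is secured because the vinyl group sits on a quaternary carbon at C8 on the far side of O1 from the metal, and the MOM ethers, chroman and pyranone tolerate anhydrous K2CO3.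

**Step 15**
Reactants: 21 tris-MOM ether-bridged pentacycle
Product: 22 5,7,5'-trihydroxy ether-bridged pentacycle
Conditions: NaHSO4·SiO2, CH2Cl2, rt
Reagents that add atoms: none
Why: Acid-catalysed acetal hydrolysis selective for phenolic MOM ethers, run in a non-nucleophilic solvent so that any ionisation of the cyclic benzylic ether can only reclose, with a solid acid too weak to protonate the monosubstituted alkene.

**Step 16**
Reactants: 22 5,7,5'-trihydroxy ether-bridged pentacycle
Product: 23 5,7,5'-triacetoxy ether-bridged pentacycle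
Conditions: Ac2O, pyridine, DMAP (cat.), rt
Reagents that add atoms: acetic anhydride CC(=O)OC(C)=O
Why: Nucleophile-catalysed O-acetylation, which exchanges the acid-labile acetals for esters that withstand Lewis acid and acyl bromide and keeps the 7-oxygen from adding to the vinyl group.

**Step 17**
Reactants: 23 5,7,5'-triacetoxy ether-bridged pentacycle
Product: 25 2-[8-acetoxy-5-(bromomethyl)-2,2-dimethylchroman-6-yl]-8-(2-methylbut-3-en-2-yl)-4-oxo-4H-chromene-3,5,7-triyl triacetate, via bromomagnesium 3-olate 24 (not isolated)
Conditions: AcBr (3 equiv), MgBr2·OEt2 (1.5 equiv), CH2Cl2, 0 °C to rt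
Reagents that add atoms: acetyl bromide CC(=O)Br; magnesium bromide diethyl etherate [Mg+2].[Br-].[Br-].CCOCC (gives Mg and Br of 24 and is re-formed)
Why: Acylative ether cleavage with an acyl bromide and a Lewis acid, in which MgBr2 chelates the C4 carbonyl and the C3 ether oxygen, bromide opens the activated benzylic C–O bond by SN2 attack as in the chelation-assisted debenzylation of ortho-acyl aryl benzyl ethers, and acetyl bromide traps olate 24 so that the ring cannot reclose.

**Step 18**
Reactants: 26 2-methylprop-1-enylmagnesium bromide; 27 tributyltin chloride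
Product: 28 tributyl(2-methylprop-1-enyl)stannane
Conditions: THF, 0 °C to rt
Reagents that add atoms: none
Why: Transmetalation of an alkenyl Grignard reagent with a trialkyltin chloride.

**Step 19**
Reactants: 25 2'-(bromomethyl)flavonol tetraacetate; 28 tributyl(2-methylprop-1-enyl)stannane
Product: 29 broussoflavonol E 3,5,7,5'-tetraacetate
Conditions: Pd2(dba)3 (2.5 mol%), AsPh3 (10 mol%), THF, 60 °C, Ar
Reagents that add atoms: none
Why: Stille coupling of a benzylic bromide with an alkenylstannane, which runs without base so that the acetates stay on and the 3-oxygen cannot displace the bromide, and which turns the former tether carbon into C1 of the prenyl chain.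

**Step 20**
Reactants: 29 broussoflavonol E 3,5,7,5'-tetraacetate
Product: 30 broussoflavonol E
Conditions: NH3 (7 M in MeOH), 0 °C to rt, Ar
Reagents that add atoms: none
Why: Aminolysis of aryl and enol acetates, mild and non-acidic so that neither the prenyl nor the 1,1-dimethylallyl group cyclises onto a neighbouring hydroxyl.

**Compound list**
1 | 2,4,6-trihydroxyacetophenone | CC(=O)c1c(O)cc(O)cc1O | starting material
2 | prenyl bromide | CC(C)=CCBr | starting material
3 | 1-[2,6-dihydroxy-4-(3-methylbut-2-enyloxy)phenyl]ethanone | CC(=O)c1c(O)cc(OCC=C(C)C)cc1O | intermediate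
4 | 4-acetyl-3,5-dihydroxy-6-(2-methylbut-3-en-2-yl)cyclohexa-2,4-dien-1-one (racemic, transient) | CC(=O)C1=C(O)C(C(C)(C)C=C)C(=O)C=C1O | intermediate
5 | 1-[2,4,6-trihydroxy-3-(2-methylbut-3-en-2-yl)phenyl]ethanone | CC(=O)c1c(O)cc(O)c(C(C)(C)C=C)c1O | intermediate
6 | 1-[2-hydroxy-4,6-bis(methoxymethoxy)-3-(2-methylbut-3-en-2-yl)phenyl]ethanone | CC(=O)c1c(OCOC)cc(OCOC)c(C(C)(C)C=C)c1O | intermediate
7 | (E)-3-(dimethylamino)-1-[2-hydroxy-4,6-bis(methoxymethoxy)-3-(2-methylbut-3-en-2-yl)phenyl]prop-2-en-1-one | CN(C)/C=C/C(=O)c1c(OCOC)cc(OCOC)c(C(C)(C)C=C)c1O | intermediate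
8 | (Z)-1-(dimethylamino)-3-[2-hydroxy-4,6-bis(methoxymethoxy)-3-(2-methylbut-3-en-2-yl)phenyl]-3-oxoprop-1-en-2-yl benzoate | CN(C)/C=C(OC(=O)c1ccccc1)/C(=O)c1c(OCOC)cc(OCOC)c(C(C)(C)C=C)c1O | intermediate
9 | 5,7-bis(methoxymethoxy)-8-(2-methylbut-3-en-2-yl)-4-oxo-4H-chromen-3-yl benzoate | C=CC(C)(C)c1c(OCOC)cc(OCOC)c2c(=O)c(OC(=O)c3ccccc3)coc12 | intermediate
10 | 3-hydroxy-5,7-bis(methoxymethoxy)-8-(2-methylbut-3-en-2-yl)-4H-chromen-4-one | C=CC(C)(C)c1c(OCOC)cc(OCOC)c2c(=O)c(O)coc12 | intermediate
11 | 3,4-dihydroxybenzaldehyde | O=Cc1ccc(O)c(O)c1 | starting material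
12 | 3-hydroxy-4-(methoxymethoxy)benzaldehyde | COCOc1ccc(C=O)cc1O | intermediate
13 | 3-chloro-3-methylbut-1-yne | C#CC(C)(C)Cl | starting material
14 | 4-(methoxymethoxy)-3-[(2-methylbut-3-yn-2-yl)oxy]benzaldehyde | C#CC(C)(C)Oc1cc(C=O)ccc1OCOC | intermediate
15 | 3-hydroxy-4-(methoxymethoxy)-2-(3-methylbuta-1,2-dienyl)benzaldehyde | CC(C)=C=Cc1c(C=O)ccc(OCOC)c1O | intermediate
16 | 8-(methoxymethoxy)-2,2-dimethyl-2H-chromene-5-carbaldehyde | O=Cc1ccc(OCOC)c2OC(C)(C)C=Cc12 | intermediate
17 | 8-(methoxymethoxy)-2,2-dimethylchromane-5-carbaldehyde | O=Cc1ccc(OCOC)c2OC(C)(C)CCc12 | intermediate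
18 | [8-(methoxymethoxy)-2,2-dimethylchroman-5-yl]methanol | OCc1ccc(OCOC)c2OC(C)(C)CCc12 | intermediate
19 | [6-bromo-8-(methoxymethoxy)-2,2-dimethylchroman-5-yl]methanol | OCc1c(Br)cc(OCOC)c2OC(C)(C)CCc12 | intermediate
20 | 3-{[6-bromo-8-(methoxymethoxy)-2,2-dimethylchroman-5-yl]methoxy}-5,7-bis(methoxymethoxy)-8-(2-methylbut-3-en-2-yl)-4H-chromen-4-one | C=CC(C)(C)c1c(OCOC)cc(OCOC)c2c(=O)c(OCc3c(Br)cc(OCOC)c4c3CCC(C)(C)O4)coc12 | intermediate
21 | tris-MOM ether-bridged pentacycle (C3–O–CH2–C2' bridge) | C=CC(C)(C)c1c(OCOC)cc(OCOC)c2c(=O)c3c(oc12)-c1cc(OCOC)c2c(c1CO3)CCC(C)(C)O2 | intermediate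
22 | 5,7,5'-trihydroxy ether-bridged pentacycle | C=CC(C)(C)c1c(O)cc(O)c2c(=O)c3c(oc12)-c1cc(O)c2c(c1CO3)CCC(C)(C)O2 | intermediate
23 | 5,7,5'-triacetoxy ether-bridged pentacycle | C=CC(C)(C)c1c(OC(C)=O)cc(OC(C)=O)c2c(=O)c3c(oc12)-c1cc(OC(C)=O)c2c(c1CO3)CCC(C)(C)O2 | intermediate
24 | bromomagnesium 3-olate of the ring-opened 2'-(bromomethyl)flavonol 5,7,5'-triacetate | C=CC(C)(C)c1c(OC(C)=O)cc(OC(C)=O)c2c(=O)c(O[Mg]Br)c(-c3cc(OC(C)=O)c4c(c3CBr)CCC(C)(C)O4)oc12 | intermediate
25 | 2-[8-acetoxy-5-(bromomethyl)-2,2-dimethylchroman-6-yl]-8-(2-methylbut-3-en-2-yl)-4-oxo-4H-chromene-3,5,7-triyl triacetate | C=CC(C)(C)c1c(OC(C)=O)cc(OC(C)=O)c2c(=O)c(OC(C)=O)c(-c3cc(OC(C)=O)c4c(c3CBr)CCC(C)(C)O4)oc12 | intermediate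
26 | 2-methylprop-1-enylmagnesium bromide | CC(C)=C[Mg]Br | starting material
27 | tributyltin chloride | CCCC[Sn](Cl)(CCCC)CCCC | starting material
28 | tributyl(2-methylprop-1-enyl)stannane | CCCC[Sn](CCCC)(CCCC)C=C(C)C | intermediate
29 | broussoflavonol E 3,5,7,5'-tetraacetate | C=CC(C)(C)c1c(OC(C)=O)cc(OC(C)=O)c2c(=O)c(OC(C)=O)c(-c3cc(OC(C)=O)c4c(c3CC=C(C)C)CCC(C)(C)O4)oc12 | intermediate
30 | broussoflavonol E | C=CC(C)(C)c1c(O)cc(O)c2c(=O)c(O)c(-c3cc(O)c4c(c3CC=C(C)C)CCC(C)(C)O4)oc12 | target

**Step count**
Total step count: 20. Longest linear sequence: 13 steps (steps 1–6, 13–17, 19, 20; the branch through steps 7–12 is equally long).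

**Steps most likely to fail**

Step 14 (direct arylation). The C2–H metalation may be slower than protodebromination of the arylpalladium species. The C2-unsubstituted pyranone may also degrade during long heating with base. The fallback replaces catalytic C–H activation by stoichiometric metalation and an intramolecular Negishi coupling. It sets out from 20. TMPZnCl·LiCl with MgCl2 in THF at 25 °C should zincate the only acidic position of ring C, leaving the aryl bromide untouched, to give the chromon-2-ylzinc chloride F1. Addition of Pd(OAc)2 and SPhos and warming to 50 °C should close the same six-membered ring. The fallback comes back to the route at 21.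

Step 17 (acylative opening). Several processes may compete:
- The tertiary alkyl aryl ether of the chroman may be opened acylatively.
- Adventitious HBr may add to the vinyl group.
- The opening may stall, because the para-acetoxy group supports the benzylic carbon only weakly.

The fallback separates C–O cleavage from halide installation. It sets out from 23. Acetolysis with Ac2O and catalytic FeCl3 in CH2Cl2 at 0 °C should give the stable 2'-(acetoxymethyl)flavonol tetraacetate F2, which can be purified. Me3SiBr in CH2Cl2 should then exchange only the benzylic acetate for bromide. The fallback comes back to the route at 25.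

Step 2 (Claisen rearrangement). At 200 °C the prenyl ether may lose isoprene. The new phenol may also add to the neighbouring 1,1-dimethylallyl group, or trigger an abnormal Claisen shift. The fallback masks every phenol as it appears. It sets out from 3. Ac2O and pyridine should give 2,6-diacetoxy-4-(3-methylbut-2-enyloxy)acetophenone F3. Rearrangement of this still symmetrical ether in PhNEt2 containing Ac2O at 190 °C should trap the liberated phenol at once as 2,4,6-triacetoxy-3-(2-methylbut-3-en-2-yl)acetophenone F4. Methanolysis with K2CO3 in MeOH comes back to the route at 5.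

**Further compounds**
F1 | step 14 | chromon-2-ylzinc chloride derived from 20 | C=CC(C)(C)c1c(OCOC)cc(OCOC)c2c(=O)c(OCc3c(Br)cc(OCOC)c4c3CCC(C)(C)O4)c([Zn]Cl)oc12
F2 | step 17 | 2'-(acetoxymethyl)flavonol 3,5,7,5'-tetraacetate | C=CC(C)(C)c1c(OC(C)=O)cc(OC(C)=O)c2c(=O)c(OC(C)=O)c(-c3cc(OC(C)=O)c4c(c3COC(C)=O)CCC(C)(C)O4)oc12
F3 | step 2 | 2,6-diacetoxy-4-(3-methylbut-2-enyloxy)acetophenone | CC(=O)Oc1cc(OCC=C(C)C)cc(OC(C)=O)c1C(C)=O
F4 | step 2 | 2,4,6-triacetoxy-3-(2-methylbut-3-en-2-yl)acetophenone | CC(=O)Oc1cc(OC(C)=O)c(C(C)(C)C=C)c(OC(C)=O)c1C(C)=O
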